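**Retrosynthetic overview**
1. The target comes from a (2S)-2-aryl-2H-chromene (flav-3-ene) by adding the C3–OH across C3=C4 anti to the C2 aryl group (Cu–boryl addition, then oxidation), followed by removal of two silyl ethers; C2 relays its configuration to C3 (2,3-trans).
2. Key disconnection C2–C1′: a racemic 2-ethoxy-2H-chromene and a 4-silyloxyphenyl boronate are joined enantioconvergently under chiral hydroxy-acid/Yb(OTf)3 catalysis.
3. Enabling feature: C2 is the acetal-type carbon of the pyran ring, bonded to ring oxygen O1 and allylic to C3=C4, which is conjugated with the A ring through C4a–C8a. A C2–OEt precursor therefore ionises to a planar, aromatic 1-benzopyrylium cation in which both acetal enantiomers become identical.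
4. The acetal comes from 7-silyloxy-5-methoxy-8-prenylcoumarin (DIBAL-H, then EtOH/H+); the 8-prenyl group comes from an aromatic Claisen rearrangement of the 7-O-(1,1-dimethylallyl) ether; the coumarin comes from 2,4-dihydroxy-6-methoxybenzaldehyde by Wittig olefination/lactonisation.
5. Ring order: A ring purchased; pyran ring closed in step 1 (lactonisation); B ring purchased and attached in step 7; no ring is formed afterwards.

Key step: step 7

Abbreviations: prenyl = 3-methylbut-2-en-1-yl; TBS = tert-butyldimethylsilyl; Bpin = 4,4,5,5-tetramethyl-1,3,2-dioxaborolan-2-yl.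

Assumption: compounds 1, 2, 5 and 11 are taken as catalogue materials, and the sense of induction of the tartaric-acid-derived catalyst in step 7 is taken to be invertible by using its antipode (from L- or D-tartaric acid); the antipode that delivers the (2S)-flav-3-ene is the one used.

Remark: the C2 descriptor changes from S (compounds 14, 15) to R (16, 17) only because the CIP ranking of C3 changes; the geometry at C2 is not altered after step 7.

**Step 1**
Reactants: 1 2,4-dihydroxy-6-methoxybenzaldehyde; 2 ethyl (triphenylphosphoranylidene)acetate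
Product: 4 7-hydroxy-5-methoxy-2H-chromen-2-one (7-hydroxy-5-methoxycoumarin), via hydroxycinnamate ester 3 (not isolated)
Conditions: PhNEt2, reflux (ca. 215 °C), N2
Reagents that add atoms: none
Why: Wittig olefination followed by thermal E/Z isomerisation and lactonisation (the classical coumarin synthesis from salicylaldehydes); the pyranone ring can close only onto the single ortho hydroxyl (the other ortho position carries OMe), which fixes the 5-OMe/7-OH pattern.

**Step 2**
Reactants: 4 7-hydroxy-5-methoxycoumarin; 5 tert-butyl 2-methylbut-3-en-2-yl carbonate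
Product: 6 5-methoxy-7-[(2-methylbut-3-en-2-yl)oxy]-2H-chromen-2-one
Conditions: Pd(PPh3)4 (3 mol%), THF, 0 °C, short reaction time
Reagents that add atoms: none
Why: Decarboxylative Tsuji–Trost O-allylation; under kinetic control the phenoxide attacks the more substituted terminus of the 1,1-dimethyl-π-allyl palladium species, giving the tertiary (reverse-prenyl) ether at the only free hydroxyl.

**Step 3**
Reactants: 6 5-methoxy-7-[(2-methylbut-3-en-2-yl)oxy]-2H-chromen-2-one
Product: 7 7-hydroxy-5-methoxy-8-(3-methylbut-2-en-1-yl)-2H-chromen-2-one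
Conditions: PhNEt2, 140–160 °C, N2
Reagents that add atoms: none
Why: Aromatic Claisen rearrangement ([3,3] shift, then tautomerisation) turns the 1,1-dimethylallyl ether into a normal prenyl group on an ortho carbon; as in the umbelliferone series, migration to C8 (between O7 and the ring oxygen) should be preferred over the more crowded C6 flanked by 5-OMe.

**Step 4**
Reactants: 7 7-hydroxy-5-methoxy-8-prenylcoumarin
Product: 8 7-[(tert-butyldimethylsilyl)oxy]-5-methoxy-8-(3-methylbut-2-en-1-yl)-2H-chromen-2-one
Conditions: TBSCl, imidazole, DMF, rt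
Reagents that add atoms: tert-butyldimethylsilyl chloride, CC(C)(C)[Si](C)(C)Cl
Why: Standard phenol silylation; the TBS ether masks the acidic 7-OH for the hydride, Lewis acid and copper steps and prevents acid-induced cyclisation of the phenol onto the prenyl alkene.

**Step 5**
Reactants: 8 7-TBSO-5-methoxy-8-prenylcoumarin
Product: 10 racemic tert-butyl{[2-ethoxy-5-methoxy-8-(3-methylbut-2-en-1-yl)-2H-chromen-7-yl]oxy}dimethylsilane, via lactol 9 (not isolated)
Conditions: DIBAL-H (1.1 equiv), CH2Cl2, −78 °C; Rochelle salt; crude lactol, EtOH, PPTS (cat.), 3 Å MS, rt; Et3N quench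
Reagents that add atoms: ethanol, CCO
Why: Partial lactone reduction (the aluminate hemiacetal is stable at −78 °C) gives the 2H-chromen-2-ol, which undergoes acid-catalysed acetal exchange with ethanol through the benzopyrylium ion; the aryl silyl ether and the prenyl alkene tolerate both operations.

**Step 6**
Reactants: 11 [4-(tert-butyldimethylsilyloxy)phenyl]boronic acid
Product: 12 diethyl [4-(tert-butyldimethylsilyloxy)phenyl]boronate
Conditions: EtOH (excess), 3 Å MS, PhMe, rt; evaporate; used crude
Reagents that add atoms: ethanol, CCO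
Why: Boronic acid esterification, an equilibrium driven to the diethyl ester by removal of water.

**Step 7**
Reactants: 10 racemic 2-ethoxy-2H-chromene acetal; 12 diethyl [4-(TBSO)phenyl]boronate
Product: 14 tert-butyl{4-[(2S)-7-(tert-butyldimethylsilyloxy)-5-methoxy-8-(3-methylbut-2-en-1-yl)-2H-chromen-2-yl]phenoxy}dimethylsilane, via benzopyrylium cation 13 (not isolated)
Conditions: tartaric acid mono(N,N-dibenzylamide) carboxylic acid catalyst (10 mol%), Yb(OTf)3 (5 mol%), EtOAc, −20 → 4 °C, dark
Reagents that add atoms: none
Why: Yb(OTf)3 ionises either enantiomer of acetal 10 to the same planar 1-benzopyrylium cation 13, while the chiral hydroxy acid exchanges onto boron of 12 to give a chiral dioxaborolanone whose ate complex with the departing ethoxide transfers the aryl group to C2 within a tight ion pair, so the racemate is funnelled into one enantiomer. The closest known reaction type is the chiral Brønsted acid/lanthanide triflate co-catalysed addition of aryl and alkenyl boronates to 2-alkoxy-2H-chromenes. No ring is closed in this step; the pyran ring is already present and only the exocyclic C2–C1′ bond is formed. The new C2 stereocentre is controlled by the catalyst (choice of tartaric acid antipode), since the substrate has no other stereocentre. The step needs C2 over C4 regioselectivity, which the peri 5-OMe group (shielding C4) and aryl delivery from the borate held at the oxocarbenium end of the ion pair should secure, and chemoselectivity over the prenyl alkene and silyl ethers, which are inert to boronates and the mild Lewis acid. Low temperature, low acid loading and exclusion of light are used so that the electron-rich product does not re-ionise at C2–O1 or ring-open, either of which would erode the ee.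

**Step 8**
Reactants: 14 (2S)-bis-TBS flav-3-ene
Product: 16 (2R,3S)-7-(tert-butyldimethylsilyloxy)-2-[4-(tert-butyldimethylsilyloxy)phenyl]-5-methoxy-8-(3-methylbut-2-en-1-yl)chroman-3-ol, via pinacol boronate 15 (not isolated)
Conditions: CuCl (5 mol%), Xantphos (6 mol%), NaOtBu (10 mol%), B2pin2 (1.3 equiv), MeOH (2 equiv), THF, rt; then NaBO3·4H2O, THF/H2O, rt
Reagents that add atoms: sodium perborate, [Na+].[O-]OB=O (oxygen of the C3–OH); bis(pinacolato)diboron, CC1(C)OB(OC1(C)C)B1OC(C)(C)C(C)(C)O1 (boron of intermediate 15 only)
Why: Copper(I)-catalysed protoboration followed by stereoretentive C–B oxidation; the nucleophilic boryl copper inserts only the aryl-conjugated C3=C4 bond (the isolated trisubstituted prenyl alkene is inert), with copper at benzylic C4 and boron at C3 on the face anti to the C2 aryl group, so the centre set in step 7 controls C3 and the 2,3-trans alcohol should result.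

**Step 9**
Reactants: 16 (2R,3S)-bis-TBS flavan-3-ol
Product: 17 8-prenylafzelechin 5-methyl ether, (2R,3S)-2-(4-hydroxyphenyl)-5-methoxy-8-(3-methylbut-2-en-1-yl)chroman-3,7-diol
Conditions: TBAF (2.2 equiv), AcOH (2.2 equiv), THF, 0 °C; aq. NH4Cl
Reagents that add atoms: none
Why: Fluoride-induced cleavage of both aryl silyl ethers; acetic acid buffering and low temperature keep the 4′-phenoxide from opening the pyran ring through a quinone methide, so C2 should not epimerise.

**Compound list**
1 | 2,4-dihydroxy-6-methoxybenzaldehyde | COc1cc(O)cc(O)c1C=O | starting material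
2 | ethyl (triphenylphosphoranylidene)acetate | CCOC(=O)C=P(c1ccccc1)(c1ccccc1)c1ccccc1 | starting material
3 | ethyl (E)-3-(2,4-dihydroxy-6-methoxyphenyl)prop-2-enoate | CCOC(=O)/C=C/c1c(O)cc(O)cc1OC | intermediate (not isolated)
4 | 7-hydroxy-5-methoxy-2H-chromen-2-one | COc1cc(O)cc2oc(=O)ccc12 | intermediate
5 | tert-butyl 2-methylbut-3-en-2-yl carbonate | CC(C)(C)OC(=O)OC(C)(C)C=C | starting material
6 | 5-methoxy-7-[(2-methylbut-3-en-2-yl)oxy]-2H-chromen-2-one | COc1cc(OC(C)(C)C=C)cc2oc(=O)ccc12 | intermediate
7 | 7-hydroxy-5-methoxy-8-(3-methylbut-2-en-1-yl)-2H-chromen-2-one | COc1cc(O)c(CC=C(C)C)c2oc(=O)ccc12 | intermediate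
8 | 7-[(tert-butyldimethylsilyl)oxy]-5-methoxy-8-(3-methylbut-2-en-1-yl)-2H-chromen-2-one | COc1cc(O[Si](C)(C)C(C)(C)C)c(CC=C(C)C)c2oc(=O)ccc12 | intermediate
9 | racemic 7-[(tert-butyldimethylsilyl)oxy]-5-methoxy-8-(3-methylbut-2-en-1-yl)-2H-chromen-2-ol (lactol) | COc1cc(O[Si](C)(C)C(C)(C)C)c(CC=C(C)C)c2c1C=CC(O)O2 | intermediate (not isolated)
10 | racemic tert-butyl{[2-ethoxy-5-methoxy-8-(3-methylbut-2-en-1-yl)-2H-chromen-7-yl]oxy}dimethylsilane | COc1cc(O[Si](C)(C)C(C)(C)C)c(CC=C(C)C)c2c1C=CC(OCC)O2 | intermediate
11 | [4-(tert-butyldimethylsilyloxy)phenyl]boronic acid | CC(C)(C)[Si](C)(C)Oc1ccc(B(O)O)cc1 | starting material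
12 | diethyl [4-(tert-butyldimethylsilyloxy)phenyl]boronate | CCOB(OCC)c1ccc(O[Si](C)(C)C(C)(C)C)cc1 | intermediate
13 | 7-[(tert-butyldimethylsilyl)oxy]-5-methoxy-8-(3-methylbut-2-en-1-yl)chromenylium (1-benzopyrylium) cation | COc1cc(O[Si](C)(C)C(C)(C)C)c(CC=C(C)C)c2[o+]cccc12 | intermediate (not isolated)
14 | tert-butyl{4-[(2S)-7-(tert-butyldimethylsilyloxy)-5-methoxy-8-(3-methylbut-2-en-1-yl)-2H-chromen-2-yl]phenoxy}dimethylsilane | COc1cc(O[Si](C)(C)C(C)(C)C)c(CC=C(C)C)c2c1C=C[C@@H](c1ccc(O[Si](C)(C)C(C)(C)C)cc1)O2 | intermediate
15 | (2S,3S)-7-(TBSO)-2-[4-(TBSO)phenyl]-5-methoxy-8-prenyl-3-(Bpin)chroman | COc1cc(O[Si](C)(C)C(C)(C)C)c(CC=C(C)C)c2c1C[C@H](B1OC(C)(C)C(C)(C)O1)[C@@H](c1ccc(O[Si](C)(C)C(C)(C)C)cc1)O2 | intermediate (not isolated)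
16 | (2R,3S)-7-(TBSO)-2-[4-(TBSO)phenyl]-5-methoxy-8-prenylchroman-3-ol | COc1cc(O[Si](C)(C)C(C)(C)C)c(CC=C(C)C)c2c1C[C@H](O)[C@@H](c1ccc(O[Si](C)(C)C(C)(C)C)cc1)O2 | intermediate
17 | 8-prenylafzelechin 5-methyl ether | COc1cc(O)c(CC=C(C)C)c2c1C[C@H](O)[C@@H](c1ccc(O)cc1)O2 | target

**Step count**
Total steps: 9. Longest linear sequence: 8 (steps 1, 2, 3, 4, 5, 7, 8, 9); step 6 is a one-step side branch.

**Steps most likely to fail**

Step 7. The aryl transfer may show insufficient facial discrimination on this very electron-rich benzopyrylium ion, or the product may lose ee by re-ionisation of C2–O1 or by electrocyclic ring opening and reclosure. The fallback moves the stereo-determining event to the next operation. It sets out from acetal 10 and boronate 12: the same boronate addition is run with a racemic or achiral hydroxy acid (for example glycolic acid) and Yb(OTf)3 at higher loading and temperature, where ee is no longer at stake, to give the racemic 2-aryl-2H-chromene, racemic bis-TBS flav-3-ene F1. F1 is then submitted to a copper(I)-catalysed kinetic resolution by enantioselective protoboration (CuCl, a chiral bisphosphine of the matched hand, NaOtBu, B2pin2, MeOH, THF) taken to about half conversion. The (S)-enantiomer should be borylated anti to the aryl group while the (R)-enantiomer is left behind. The fallback comes back to the route at boronate 15, which is oxidised as in step 8.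

Step 8. Insertion of the boryl copper species into the electron-rich, peri-hindered C3=C4 bond may be slow, facial selectivity may be incomplete, or the alkoxide base may start to remove aryl silyl ethers. The fallback sets out from flav-3-ene 14 and uses an electrophilic borane instead of a nucleophilic boryl metal: 9-BBN (THF, 0 °C → rt). On steric grounds 9-BBN should discriminate the cis-disubstituted ring alkene from the trisubstituted prenyl alkene. The donor-substituted A ring directs hydride to benzylic C4 and boron to C3, anti to the aryl group, giving the B-alkyl-9-BBN adduct, (2S,3S)-3-(9-borabicyclo[3.3.1]nonan-9-yl) flavan F2. Oxidation (NaBO3 or H2O2/NaOH, 0 °C) comes back to the route at 16.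

Step 3. The allyl unit may migrate competitively to C6, and the ortho-prenyl phenol may cyclise further on prolonged heating. The fallback sets out from aldehyde 1 and carries out the rearrangement before the pyranone ring exists, where the hydrogen bond between 2-OH and the formyl group biases migration to the carbon between the two oxygens. Selective O-alkylation of the non-chelated 4-OH of 1 with carbonate 5 (Pd(PPh3)4, THF, 0 °C) gives 2-hydroxy-6-methoxy-4-[(2-methylbut-3-en-2-yl)oxy]benzaldehyde F3. Claisen rearrangement (Eu(fod)3 cat., CHCl3, 60 °C) gives 2,4-dihydroxy-6-methoxy-3-(3-methylbut-2-en-1-yl)benzaldehyde F4. Wittig olefination with ylide 2 in hot PhNEt2 proceeds through ethyl (E)-3-[2,4-dihydroxy-6-methoxy-3-(3-methylbut-2-en-1-yl)phenyl]prop-2-enoate F5, which lactonises onto the only ortho hydroxyl. The fallback comes back to the route at coumarin 7.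

**Further compounds**
F1 | step 7 | racemic tert-butyl{4-[7-(tert-butyldimethylsilyloxy)-5-methoxy-8-(3-methylbut-2-en-1-yl)-2H-chromen-2-yl]phenoxy}dimethylsilane | COc1cc(O[Si](C)(C)C(C)(C)C)c(CC=C(C)C)c2c1C=CC(c1ccc(O[Si](C)(C)C(C)(C)C)cc1)O2
F2 | step 8 | (2S,3S)-3-(9-borabicyclo[3.3.1]nonan-9-yl)-7-(TBSO)-2-[4-(TBSO)phenyl]-5-methoxy-8-prenylchroman | COc1cc(O[Si](C)(C)C(C)(C)C)c(CC=C(C)C)c2c1C[C@H](B1C3CCCC1CCC3)[C@@H](c1ccc(O[Si](C)(C)C(C)(C)C)cc1)O2
F3 | step 3 | 2-hydroxy-6-methoxy-4-[(2-methylbut-3-en-2-yl)oxy]benzaldehyde | COc1cc(OC(C)(C)C=C)cc(O)c1C=O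
F4 | step 3 | 2,4-dihydroxy-6-methoxy-3-(3-methylbut-2-en-1-yl)benzaldehyde | COc1cc(O)c(CC=C(C)C)c(O)c1C=O
F5 | step 3 | ethyl (E)-3-[2,4-dihydroxy-6-methoxy-3-(3-methylbut-2-en-1-yl)phenyl]prop-2-enoate | CCOC(=O)/C=C/c1c(O)c(CC=C(C)C)c(O)cc1OC
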